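**Plan**

- Numbering: cyclohexane C5–C10, with C10 quaternary (methyl C14, vinyl C1=C2), C9 a CH2, C8 carrying the ester oxygen, C7/C6 fused to the γ-lactone O6–C12(=O)–C11(C13H3)–C7, and C5 carrying C4(=C3H2)C15H2OH.
- Retrosynthetic cuts, in order: the O8–acyl ester bond, the C15–O bond (allylic C–H), the lactone bond O6–C12, the ring bond C5–C6, the C7–C8 bond, and the C10–C5 bond.
- Enabling feature: on the cyclohexane the lactone carbinol C6 and its neighbour C5, which bears a 1,1-disubstituted alkene (C4=C3H2), are trans-diequatorial. This is the 2-isopropenylcyclohexanol pattern that a C6 aldehyde and a C5=C4(CH3)2 alkene give in a carbonyl-ene reaction.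
- Forward order: the acyclic chain C8–C9–C10(–C5=C4) is made first and joined to the C6–C7–C11–C12 unit by aldol (C7–C8). The cyclohexane then closes (C5–C6), the γ-lactone closes (O6–C12), the C8 ester is attached, C15 is hydroxylated and the side-chain diol is unmasked.
- Stereochemistry: C10 from a chiral copper–carbene catalyst; C7 and C8 from the (S)-4-benzyloxazolidinone auxiliary; C11 from (R)-2-methylsuccinic acid; C5 and C6 from the chair transition state of the ring closure; C3′ from methyl (R)-glycerate acetonide.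

Key step: step 13

Assumption: the (4S,5S) enantiomer of the sulfonate-bearing imidazolinium carbene precursor is taken to give (R)-8 in step 3; if the sense of induction is the opposite, its enantiomer is used and nothing else changes.
Remark: the CIP labels at C5 and C7 change along the route because substituent priorities change; no stereocentre is inverted after it is set.

**Route**

Step 1
Reactants: 1 tert-butyl(but-3-yn-1-yloxy)dimethylsilane
Product: 4 (E)-5-(tert-butyldimethylsilyloxy)-3-methylpent-2-en-1-ol, via alkenyldimethylalane 2 (not isolated), via lithium alkenylalanate 3 (not isolated)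
Conditions: Me3Al, Cp2ZrCl2 (0.2 equiv), CH2Cl2, 0 °C → rt; n-BuLi, THF/hexane, −78 °C; (CH2O)n, −78 °C → rt; cold 1 M HCl
Reagents that add atoms: trimethylaluminium C[Al](C)C; formaldehyde (as paraformaldehyde) C=O
Why: Zirconium-catalysed syn-methylalumination of the terminal alkyne (Negishi carboalumination) puts the methyl group on the internal carbon and aluminium on the terminus, and the derived alanate adds to formaldehyde with retention, so the trisubstituted alkene should form as the E isomer only.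

Step 2
Reactants: 4 (E)-5-(tert-butyldimethylsilyloxy)-3-methylpent-2-en-1-ol
Product: 5 (E)-5-(tert-butyldimethylsilyloxy)-3-methylpent-2-en-1-yl diethyl phosphate
Conditions: ClP(O)(OEt)2, Et3N, DMAP (cat.), CH2Cl2, 0 °C
Reagents that add atoms: diethyl chlorophosphate CCOP(=O)(Cl)OCC
Why: O-Phosphorylation of the primary allylic alcohol installs the leaving group used for copper-catalysed SN2′ substitution.

Step 3
Reactants: 5 (E)-5-(tert-butyldimethylsilyloxy)-3-methylpent-2-en-1-yl diethyl phosphate; 6 2-methylprop-1-enylmagnesium bromide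
Product: 8 (R)-tert-butyl[(3-ethenyl-3,5-dimethylhex-4-en-1-yl)oxy]dimethylsilane, via diisobutyl(2-methylprop-1-enyl)alane 7 (not isolated)
Conditions: 6, iBu2AlCl, THF/hexane, 0 °C → rt; then 5, CuCl2·2H2O (5 mol %), 2-[(4S,5S)-3-mesityl-4,5-diphenyl-4,5-dihydroimidazol-3-ium-1-yl]benzenesulfonate (5.5 mol %), THF, −30 → −15 °C; cold 1 M HCl
Reagents that add atoms: none
Why: Copper–carbene-catalysed enantioselective allylic substitution of E-trisubstituted allylic phosphates by alkenylalanes is an established SN2′ route to vinyl-bearing all-carbon quaternary centres, the alane transfers its alkenyl group in preference to isobutyl, and the chiral sulfonate-bridged carbene on copper selects the alkene face so that C10 should form as R.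

Step 4
Reactants: 8 (R)-tert-butyl[(3-ethenyl-3,5-dimethylhex-4-en-1-yl)oxy]dimethylsilane
Product: 9 (R)-3-ethenyl-3,5-dimethylhex-4-en-1-ol
Conditions: Bu4NF, THF, 0 °C → rt
Reagents that add atoms: none
Why: Fluoride-mediated desilylation frees the primary alcohol and leaves the 1,4-diene untouched.

Step 5
Reactants: 9 (R)-3-ethenyl-3,5-dimethylhex-4-en-1-ol
Product: 10 (R)-3-ethenyl-3,5-dimethylhex-4-enal
Conditions: Dess–Martin periodinane, CH2Cl2, 0 °C → rt; used as a solution (volatile)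
Reagents that add atoms: none
Why: Dess–Martin oxidation gives the aldehyde under neutral conditions, and the β-quaternary centre cannot epimerise while the alkenes cannot move into conjugation.

Step 6
Reactants: 11 (R)-2-methylbutanedioic acid
Product: 12 (R)-3-methyloxolane-2,5-dione
Conditions: AcCl, reflux; evaporate
Reagents that add atoms: none
Why: Acetyl chloride dehydrates the 1,4-diacid to its cyclic anhydride without base, so the C11 stereocentre is not at risk.

Step 7
Reactants: 12 (R)-3-methyloxolane-2,5-dione; 13 (S)-4-benzyl-1,3-oxazolidin-2-one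
Product: 15 (2R)-4-[(4S)-4-benzyl-2-oxo-1,3-oxazolidin-3-yl]-2-methyl-4-oxobutanoic acid, via lithium oxazolidinide 14 (not isolated)
Conditions: 13, n-BuLi, THF, −78 °C; then 12, −78 → 0 °C; aq. HCl
Reagents that add atoms: none
Why: N-Acylation of the lithiated oxazolidinone by ring opening of the anhydride should take place at the less hindered carbonyl next to CH2, which leaves the free acid on the methyl-bearing carbon, and a minor regioisomer would be removed by chromatography after step 8.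

Step 8
Reactants: 15 (2R)-4-[(4S)-4-benzyl-2-oxo-1,3-oxazolidin-3-yl]-2-methyl-4-oxobutanoic acid
Product: 16 tert-butyl (2R)-4-[(4S)-4-benzyl-2-oxo-1,3-oxazolidin-3-yl]-2-methyl-4-oxobutanoate
Conditions: tert-butyl 2,2,2-trichloroacetimidate, BF3·OEt2 (cat.), CH2Cl2/cyclohexane, rt
Reagents that add atoms: tert-butyl 2,2,2-trichloroacetimidate CC(C)(C)OC(=N)C(Cl)(Cl)Cl
Why: Acid-catalysed tert-butylation with the trichloroacetimidate needs no base, so the imide and C11 are safe, and the bulky ester is chosen because it withstands γ-lactonisation by the neighbouring hydroxyls and reduction by LiBH4 in steps 9 to 12.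

Step 9
Reactants: 16 tert-butyl (2R)-4-[(4S)-4-benzyl-2-oxo-1,3-oxazolidin-3-yl]-2-methyl-4-oxobutanoate; 10 (R)-3-ethenyl-3,5-dimethylhex-4-enal
Product: 18 tert-butyl (2R,3S,4R,6R)-3-[(4S)-4-benzyl-2-oxo-1,3-oxazolidine-3-carbonyl]-6-ethenyl-4-hydroxy-2,6,8-trimethylnon-7-enoate, via dibutylboron Z-enolate 17 (not isolated)
Conditions: Bu2BOTf, iPr2NEt, CH2Cl2, −78 → 0 °C; 10, −78 → 0 °C; pH 7 buffer, MeOH, H2O2, 0 °C
Reagents that add atoms: none
Why: Evans syn-aldol reaction in which the Z-boron enolate adds to the aldehyde through a closed chair transition state on the face opposite the benzyl group of the auxiliary, which sets C7 (S) and C8 (R) in the syn relationship that becomes trans-diequatorial on the ring.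

Step 10
Reactants: 18 tert-butyl (2R,3S,4R,6R)-3-[(4S)-4-benzyl-2-oxo-1,3-oxazolidine-3-carbonyl]-6-ethenyl-4-hydroxy-2,6,8-trimethylnon-7-enoate
Product: 19 tert-butyl (2R,3S,4R,6R)-3-[(4S)-4-benzyl-2-oxo-1,3-oxazolidine-3-carbonyl]-4-(tert-butyldimethylsilyloxy)-6-ethenyl-2,6,8-trimethylnon-7-enoate
Conditions: TBSOTf, 2,6-lutidine, CH2Cl2, −78 → 0 °C
Reagents that add atoms: tert-butyldimethylsilyl trifluoromethanesulfonate CC(C)(C)[Si](C)(C)OS(=O)(=O)C(F)(F)F
Why: The silyl triflate with 2,6-lutidine silylates the hindered aldol hydroxyl at low temperature without retro-aldol cleavage or loss of the tert-butyl ester.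

Step 11
Reactants: 19 tert-butyl (2R,3S,4R,6R)-3-[(4S)-4-benzyl-2-oxo-1,3-oxazolidine-3-carbonyl]-4-(tert-butyldimethylsilyloxy)-6-ethenyl-2,6,8-trimethylnon-7-enoate
Product: 20 tert-butyl (2R,3R,4R,6R)-4-(tert-butyldimethylsilyloxy)-6-ethenyl-3-(hydroxymethyl)-2,6,8-trimethylnon-7-enoate
Conditions: LiBH4, Et2O, H2O (1 equiv), 0 °C
Reagents that add atoms: none
Why: LiBH4 reduces the exocyclic imide carbonyl far faster than a tert-butyl ester, so the auxiliary is released and C6 appears as a primary alcohol that does not lactonise onto the hindered ester.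

Step 12
Reactants: 20 tert-butyl (2R,3R,4R,6R)-4-(tert-butyldimethylsilyloxy)-6-ethenyl-3-(hydroxymethyl)-2,6,8-trimethylnon-7-enoate
Product: 21 tert-butyl (2R,3S,4R,6R)-4-(tert-butyldimethylsilyloxy)-6-ethenyl-3-formyl-2,6,8-trimethylnon-7-enoate
Conditions: Dess–Martin periodinane, pyridine, CH2Cl2, 0 °C; used at once
Reagents that add atoms: none
Why: Pyridine-buffered Dess–Martin oxidation gives the α-branched β-silyloxy aldehyde without epimerisation at C7 or β-elimination.

Step 13
Reactants: 21 tert-butyl (2R,3S,4R,6R)-4-(tert-butyldimethylsilyloxy)-6-ethenyl-3-formyl-2,6,8-trimethylnon-7-enoate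
Product: 22 tert-butyl (2R)-2-[(1R,2S,3R,4R,6R)-6-(tert-butyldimethylsilyloxy)-4-ethenyl-2-hydroxy-4-methyl-3-(prop-1-en-2-yl)cyclohexyl]propanoate
Conditions: Me2AlCl (2 equiv), CH2Cl2, −78 → −40 °C; cold 1 M HCl
Reagents that add atoms: none
Why: Me2AlCl binds the aldehyde oxygen at C6, the C5=C4 π bond attacks C6 through C5 while a hydrogen of one C4 methyl group passes to oxygen in a six-membered ene array (concerted, asynchronous), and the resulting alkoxide loses methane from aluminium, which removes the only proton source that could ionise C4. The closest known reaction is the Lewis-acid-promoted carbonyl-ene cyclisation of 6-alkenals that carry a trisubstituted alkene, citronellal to isopulegol. The cyclohexane C5–C10 closes in the 6-exo mode: C5 bonds to C6, C4 stays outside the ring and becomes the 1,1-disubstituted alkene C4=CH2, and O6 also ends outside the ring. C6 and C5 are set by a chair transition state in which the C7 side chain and the C8 silyloxy group are equatorial and the forming C6–O and C5–C4 substituents also take equatorial, mutually trans places, because an axial C6–O would be 1,3-diaxial to the axial C10 methyl and the flipped chair would put the C7, C8 and vinyl groups axial. The step needs chemoselectivity for the 2-methylprop-1-enyl group over the vinyl group, which the substrate secures because the vinyl group has no allylic hydrogen and could only react through a primary cation or a seven-membered ring, and it needs the aldehyde to be the only strong acceptor, which holds because the tert-butyl ester is far less electrophilic. The low temperature and the non-protic Lewis acid should also keep the C7 stereocentre and the β-silyloxy group intact.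

Step 14
Reactants: 22 tert-butyl (2R)-2-[(1R,2S,3R,4R,6R)-6-(tert-butyldimethylsilyloxy)-4-ethenyl-2-hydroxy-4-methyl-3-(prop-1-en-2-yl)cyclohexyl]propanoate
Product: 25 (3R,3aR,4R,6R,7R,7aS)-4-(tert-butyldimethylsilyloxy)-6-ethenyl-3,6-dimethyl-7-(prop-1-en-2-yl)hexahydro-1-benzofuran-2(3H)-one, via bis(trimethylsilyl) derivative 23 (not isolated), via hydroxy acid 24 (not isolated)
Conditions: TMSOTf (3 equiv), 2,6-lutidine, CH2Cl2, 0 °C → rt; 10% aq. citric acid, THF, 0 °C; then DCC, DMAP (cat.), CH2Cl2, 0 °C → rt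
Reagents that add atoms: none
Why: The silyl triflate with 2,6-lutidine cleaves the tert-butyl ester with loss of isobutene under buffered conditions that spare the secondary TBS ether and both 1,1-disubstituted alkenes, dilute acid then frees the acid and the C6 hydroxyl, and carbodiimide activation (Steglich-type lactonisation) closes the five-membered lactone onto O6, the only free hydroxyl, since O8 is blocked.

Step 15
Reactants: 25 (3R,3aR,4R,6R,7R,7aS)-4-(tert-butyldimethylsilyloxy)-6-ethenyl-3,6-dimethyl-7-(prop-1-en-2-yl)hexahydro-1-benzofuran-2(3H)-one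
Product: 26 (3R,3aS,4R,6R,7R,7aS)-6-ethenyl-4-hydroxy-3,6-dimethyl-7-(prop-1-en-2-yl)hexahydro-1-benzofuran-2(3H)-one
Conditions: HF·pyridine, pyridine, THF, 0 °C → rt
Reagents that add atoms: none
Why: HF·pyridine removes the secondary silyl ether under mildly acidic conditions in which no C8 alkoxide forms, so the lactone should stay on O6 and not migrate to O8.

Step 16
Reactants: 27 methyl (R)-2,2-dimethyl-1,3-dioxolane-4-carboxylate
Product: 29 1-[(4R)-2,2-dimethyl-1,3-dioxolan-4-yl]ethan-1-one, via Weinreb amide 28 (not isolated)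
Conditions: MeNHOMe·HCl, iPrMgCl, THF, −20 °C; then MeMgBr, −20 → 0 °C; aq. NH4Cl
Reagents that add atoms: methylmagnesium bromide C[Mg]Br
Why: The ester is converted in the flask into its Weinreb amide, whose chelated tetrahedral adduct with MeMgBr stops at the ketone stage and shields the α-alkoxy stereocentre from enolisation until work-up.

Step 17
Reactants: 29 1-[(4R)-2,2-dimethyl-1,3-dioxolan-4-yl]ethan-1-one
Product: 31 1-[(4R)-2,2-dimethyl-1,3-dioxolan-4-yl]ethenyl trifluoromethanesulfonate, via potassium enolate 30 (not isolated)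
Conditions: KN(SiMe3)2, THF, −78 °C; PhNTf2, −78 → 0 °C
Reagents that add atoms: N-phenylbis(trifluoromethanesulfonimide) O=S(=O)(N(c1ccccc1)S(=O)(=O)C(F)(F)F)C(F)(F)F
Why: Kinetic deprotonation with a bulky amide base at −78 °C takes place at the methyl group and not at the alkoxy-bearing α-carbon, and the enolate is trapped on oxygen by the triflimide to give the 1,1-disubstituted enol triflate.

Step 18
Reactants: 31 1-[(4R)-2,2-dimethyl-1,3-dioxolan-4-yl]ethenyl trifluoromethanesulfonate
Product: 32 2-[(4S)-2,2-dimethyl-1,3-dioxolan-4-yl]prop-2-enoic acid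
Conditions: Pd(OAc)2 (5 mol %), dppp (6 mol %), CO (1 atm), Et3N, DMF/H2O, 60 °C; acidify cold to pH 4
Reagents that add atoms: carbon monoxide [C-]#[O+]; water O
Why: Palladium-catalysed hydroxycarbonylation of the enol triflate (oxidative addition, CO insertion, hydrolysis of the acylpalladium species) converts C–OTf into C–CO2H and does not involve the dioxolane stereocentre.

Step 19
Reactants: 26 (3R,3aS,4R,6R,7R,7aS)-6-ethenyl-4-hydroxy-3,6-dimethyl-7-(prop-1-en-2-yl)hexahydro-1-benzofuran-2(3H)-one; 32 2-[(4S)-2,2-dimethyl-1,3-dioxolan-4-yl]prop-2-enoic acid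
Product: 34 (3R,3aS,4R,6R,7R,7aS)-6-ethenyl-3,6-dimethyl-2-oxo-7-(prop-1-en-2-yl)octahydro-1-benzofuran-4-yl 2-[(4S)-2,2-dimethyl-1,3-dioxolan-4-yl]prop-2-enoate, via mixed anhydride 33 (not isolated)
Conditions: 32, 2,4,6-trichlorobenzoyl chloride, Et3N (1 equiv), toluene, rt; then 26, DMAP, toluene, rt
Reagents that add atoms: none
Why: Yamaguchi esterification, in which the preformed mixed anhydride acylates the equatorial secondary C8 hydroxyl under DMAP catalysis at room temperature, conditions under which the lactone, the exocyclic acrylate alkene and the acetonide should all survive.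

Step 20
Reactants: 34 (3R,3aS,4R,6R,7R,7aS)-6-ethenyl-3,6-dimethyl-2-oxo-7-(prop-1-en-2-yl)octahydro-1-benzofuran-4-yl 2-[(4S)-2,2-dimethyl-1,3-dioxolan-4-yl]prop-2-enoate
Product: 35 (3R,3aS,4R,6R,7S,7aS)-6-ethenyl-7-(3-hydroxyprop-1-en-2-yl)-3,6-dimethyl-2-oxooctahydro-1-benzofuran-4-yl 2-[(4S)-2,2-dimethyl-1,3-dioxolan-4-yl]prop-2-enoate
Conditions: SeO2 (0.5 equiv), t-BuOOH (2 equiv), CH2Cl2, 0 °C → rt, stopped before full conversion
Reagents that add atoms: tert-butyl hydroperoxide CC(C)(C)OO; selenium dioxide O=[Se]=O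
Why: Allylic oxidation by selenium dioxide (ene reaction then [2,3]-sigmatropic shift) with t-BuOOH as reoxidant should occur at the isopropenyl methyl C15, because C5–H is shielded by C10 and C6, the vinyl group has no allylic hydrogen and the acrylate alkene is too electron-poor to react.

Step 21
Reactants: 35 (3R,3aS,4R,6R,7S,7aS)-6-ethenyl-7-(3-hydroxyprop-1-en-2-yl)-3,6-dimethyl-2-oxooctahydro-1-benzofuran-4-yl 2-[(4S)-2,2-dimethyl-1,3-dioxolan-4-yl]prop-2-enoate
Product: 36 (3R,3aS,4R,6R,7S,7aS)-6-ethenyl-7-(3-hydroxyprop-1-en-2-yl)-3,6-dimethyl-2-oxooctahydro-1-benzofuran-4-yl (3S)-3,4-dihydroxy-2-methylidenebutanoate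
Conditions: AcOH/H2O (4:1), rt → 35 °C
Reagents that add atoms: none
Why: Aqueous acetic acid hydrolyses the terminal acetonide and leaves both esters and the allylic alcohol intact, and base is avoided because the freed 4′-hydroxyl could otherwise lactonise and expel O8.

**Compound list**

1 | tert-butyl(but-3-yn-1-yloxy)dimethylsilane | C#CCCO[Si](C)(C)C(C)(C)C | starting material
2 | (E)-[4-(tert-butyldimethylsilyloxy)-2-methylbut-1-en-1-yl]dimethylalane | C[Al](C)/C=C(\C)CCO[Si](C)(C)C(C)(C)C | intermediate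
3 | lithium butyl[(E)-4-(tert-butyldimethylsilyloxy)-2-methylbut-1-en-1-yl]dimethylaluminate | [Li+].CCCC[Al-](C)(C)/C=C(\C)CCO[Si](C)(C)C(C)(C)C | intermediate
4 | (E)-5-(tert-butyldimethylsilyloxy)-3-methylpent-2-en-1-ol | OC/C=C(\C)CCO[Si](C)(C)C(C)(C)C | intermediate
5 | (E)-5-(tert-butyldimethylsilyloxy)-3-methylpent-2-en-1-yl diethyl phosphate | CCOP(=O)(OCC)OC/C=C(\C)CCO[Si](C)(C)C(C)(C)C | intermediate
6 | 2-methylprop-1-enylmagnesium bromide | CC(C)=C[Mg]Br | starting material
7 | diisobutyl(2-methylprop-1-enyl)alane | CC(C)C[Al](CC(C)C)C=C(C)C | intermediate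
8 | (R)-tert-butyl[(3-ethenyl-3,5-dimethylhex-4-en-1-yl)oxy]dimethylsilane | C=C[C@@](C)(CCO[Si](C)(C)C(C)(C)C)C=C(C)C | intermediate
9 | (R)-3-ethenyl-3,5-dimethylhex-4-en-1-ol | C=C[C@@](C)(CCO)C=C(C)C | intermediate
10 | (R)-3-ethenyl-3,5-dimethylhex-4-enal | C=C[C@@](C)(CC=O)C=C(C)C | intermediate
11 | (R)-2-methylbutanedioic acid ((R)-2-methylsuccinic acid) | C[C@H](CC(=O)O)C(=O)O | starting material
12 | (R)-3-methyloxolane-2,5-dione | C[C@@H]1CC(=O)OC1=O | intermediate
13 | (S)-4-benzyl-1,3-oxazolidin-2-one | O=C1OC[C@H](Cc2ccccc2)N1 | starting material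
14 | lithium (4S)-4-benzyl-2-oxo-1,3-oxazolidin-3-ide | [Li+].O=C1OC[C@H](Cc2ccccc2)[N-]1 | intermediate
15 | (2R)-4-[(4S)-4-benzyl-2-oxo-1,3-oxazolidin-3-yl]-2-methyl-4-oxobutanoic acid | C[C@H](CC(=O)N1[C@@H](Cc2ccccc2)COC1=O)C(=O)O | intermediate
16 | tert-butyl (2R)-4-[(4S)-4-benzyl-2-oxo-1,3-oxazolidin-3-yl]-2-methyl-4-oxobutanoate | C[C@H](CC(=O)N1[C@@H](Cc2ccccc2)COC1=O)C(=O)OC(C)(C)C | intermediate
17 | dibutylboron Z-enolate of imide 16 (C11 as in 16) | CCCCB(CCCC)O/C(=C\[C@@H](C)C(=O)OC(C)(C)C)N1[C@@H](Cc2ccccc2)COC1=O | intermediate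
18 | tert-butyl (2R,3S,4R,6R)-3-[(4S)-4-benzyl-2-oxo-1,3-oxazolidine-3-carbonyl]-6-ethenyl-4-hydroxy-2,6,8-trimethylnon-7-enoate | O=C(N1[C@@H](Cc2ccccc2)COC1=O)[C@@H]([C@@H](C)C(=O)OC(C)(C)C)[C@H](O)C[C@](C)(C=C)C=C(C)C | intermediate
19 | tert-butyl (2R,3S,4R,6R)-3-[(4S)-4-benzyl-2-oxo-1,3-oxazolidine-3-carbonyl]-4-(tert-butyldimethylsilyloxy)-6-ethenyl-2,6,8-trimethylnon-7-enoate | O=C(N1[C@@H](Cc2ccccc2)COC1=O)[C@@H]([C@@H](C)C(=O)OC(C)(C)C)[C@H](O[Si](C)(C)C(C)(C)C)C[C@](C)(C=C)C=C(C)C | intermediate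
20 | tert-butyl (2R,3R,4R,6R)-4-(tert-butyldimethylsilyloxy)-6-ethenyl-3-(hydroxymethyl)-2,6,8-trimethylnon-7-enoate | OC[C@@H]([C@@H](C)C(=O)OC(C)(C)C)[C@H](O[Si](C)(C)C(C)(C)C)C[C@](C)(C=C)C=C(C)C | intermediate
21 | tert-butyl (2R,3S,4R,6R)-4-(tert-butyldimethylsilyloxy)-6-ethenyl-3-formyl-2,6,8-trimethylnon-7-enoate | O=C[C@@H]([C@@H](C)C(=O)OC(C)(C)C)[C@H](O[Si](C)(C)C(C)(C)C)C[C@](C)(C=C)C=C(C)C | intermediate
22 | tert-butyl (2R)-2-[(1R,2S,3R,4R,6R)-6-(tert-butyldimethylsilyloxy)-4-ethenyl-2-hydroxy-4-methyl-3-(prop-1-en-2-yl)cyclohexyl]propanoate | C=C[C@@]1(C)C[C@@H](O[Si](C)(C)C(C)(C)C)[C@H]([C@@H](C)C(=O)OC(C)(C)C)[C@@H](O)[C@@H]1C(C)=C | intermediate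
23 | trimethylsilyl ester of acid 24 with the C6 hydroxyl as its trimethylsilyl ether (configuration as in 22) | C=C[C@@]1(C)C[C@@H](O[Si](C)(C)C(C)(C)C)[C@H]([C@@H](C)C(=O)O[Si](C)(C)C)[C@@H](O[Si](C)(C)C)[C@@H]1C(C)=C | intermediate
24 | (2R)-2-[(1R,2S,3R,4R,6R)-6-(tert-butyldimethylsilyloxy)-4-ethenyl-2-hydroxy-4-methyl-3-(prop-1-en-2-yl)cyclohexyl]propanoic acid | C=C[C@@]1(C)C[C@@H](O[Si](C)(C)C(C)(C)C)[C@H]([C@@H](C)C(=O)O)[C@@H](O)[C@@H]1C(C)=C | intermediate
25 | (3R,3aR,4R,6R,7R,7aS)-4-(tert-butyldimethylsilyloxy)-6-ethenyl-3,6-dimethyl-7-(prop-1-en-2-yl)hexahydro-1-benzofuran-2(3H)-one | C=C[C@@]1(C)C[C@@H](O[Si](C)(C)C(C)(C)C)[C@H]2[C@@H](OC(=O)[C@@H]2C)[C@@H]1C(C)=C | intermediate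
26 | (3R,3aS,4R,6R,7R,7aS)-6-ethenyl-4-hydroxy-3,6-dimethyl-7-(prop-1-en-2-yl)hexahydro-1-benzofuran-2(3H)-one | C=C[C@@]1(C)C[C@@H](O)[C@H]2[C@@H](OC(=O)[C@@H]2C)[C@@H]1C(C)=C | intermediate
27 | methyl (R)-2,2-dimethyl-1,3-dioxolane-4-carboxylate | COC(=O)[C@H]1COC(C)(C)O1 | starting material
28 | (4R)-N-methoxy-N,2,2-trimethyl-1,3-dioxolane-4-carboxamide | CON(C)C(=O)[C@H]1COC(C)(C)O1 | intermediate
29 | 1-[(4R)-2,2-dimethyl-1,3-dioxolan-4-yl]ethan-1-one | CC(=O)[C@H]1COC(C)(C)O1 | intermediate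
30 | potassium 1-[(4R)-2,2-dimethyl-1,3-dioxolan-4-yl]ethen-1-olate | [K+].[O-]C(=C)[C@H]1COC(C)(C)O1 | intermediate
31 | 1-[(4R)-2,2-dimethyl-1,3-dioxolan-4-yl]ethenyl trifluoromethanesulfonate | C=C(OS(=O)(=O)C(F)(F)F)[C@H]1COC(C)(C)O1 | intermediate
32 | 2-[(4S)-2,2-dimethyl-1,3-dioxolan-4-yl]prop-2-enoic acid | C=C(C(=O)O)[C@H]1COC(C)(C)O1 | intermediate
33 | 2-[(4S)-2,2-dimethyl-1,3-dioxolan-4-yl]prop-2-enoic 2,4,6-trichlorobenzoic anhydride | C=C(C(=O)OC(=O)c1c(Cl)cc(Cl)cc1Cl)[C@H]2COC(C)(C)O2 | intermediate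
34 | (3R,3aS,4R,6R,7R,7aS)-6-ethenyl-3,6-dimethyl-2-oxo-7-(prop-1-en-2-yl)octahydro-1-benzofuran-4-yl 2-[(4S)-2,2-dimethyl-1,3-dioxolan-4-yl]prop-2-enoate | C=C[C@@]1(C)C[C@@H](OC(=O)C(=C)[C@H]3COC(C)(C)O3)[C@H]2[C@@H](OC(=O)[C@@H]2C)[C@@H]1C(C)=C | intermediate
35 | (3R,3aS,4R,6R,7S,7aS)-6-ethenyl-7-(3-hydroxyprop-1-en-2-yl)-3,6-dimethyl-2-oxooctahydro-1-benzofuran-4-yl 2-[(4S)-2,2-dimethyl-1,3-dioxolan-4-yl]prop-2-enoate | C=C[C@@]1(C)C[C@@H](OC(=O)C(=C)[C@H]3COC(C)(C)O3)[C@H]2[C@@H](OC(=O)[C@@H]2C)[C@@H]1C(=C)CO | intermediate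
36 | (3R,3aS,4R,6R,7S,7aS)-6-ethenyl-7-(3-hydroxyprop-1-en-2-yl)-3,6-dimethyl-2-oxooctahydro-1-benzofuran-4-yl (3S)-3,4-dihydroxy-2-methylidenebutanoate (CNP0260337.1) | C=C[C@@]1(C)C[C@@H](OC(=O)C(=C)[C@H](O)CO)[C@H]2[C@@H](OC(=O)[C@@H]2C)[C@@H]1C(=C)CO | target

**Totals**

Total step count: 21. Longest linear sequence: 15 steps (steps 1–5, 9–15, 19–21).

**Steps most likely to fail**

1. Step 3 (C10 quaternary centre). What may go wrong: poor face selectivity, competing direct SN2 substitution, or transfer of an isobutyl group with the β,β-disubstituted alkenylalane. The fallback sets out from 4 and comes back at 8. Sharpless asymmetric epoxidation of 4 (Ti(OiPr)4, L-(+)-diethyl tartrate, t-BuOOH, 4 Å MS, CH2Cl2, −20 °C) should give [(2S,3S)-3-[2-(tert-butyldimethylsilyloxy)ethyl]-3-methyloxiran-2-yl]methanol F1. Alane 7, made as in step 3, should open the aluminium-bound epoxy alkoxide at the tertiary carbon with inversion (hexane/CH2Cl2, 0 °C) to give (2R,3S)-3-[2-(tert-butyldimethylsilyloxy)ethyl]-3,5-dimethylhex-4-ene-1,2-diol F2. NaIO4 in THF/H2O cleaves the diol to (2S)-2-[2-(tert-butyldimethylsilyloxy)ethyl]-2,4-dimethylpent-3-enal F3, and Ph3P=CH2 (from Ph3PCH3Br and KOtBu, THF, 0 °C) turns the formyl group into the vinyl group of 8. The C10 configuration then comes from the tartrate and a stereospecific epoxide opening, not from a catalyst-controlled C–C bond formation.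

2. Step 13 (ring closure). What may go wrong: ionisation to a tertiary C4 cation followed by chloride capture or alkene migration, methyl transfer from aluminium to C6, or erosion of the trans selectivity. The fallback sets out from 20 and comes back at 22, and forms the same C5–C6 bond with reversed polarity. Ene-type chlorination of the 2-methylprop-1-enyl group of 20 with Ca(OCl)2 and solid CO2 (CH2Cl2/H2O, 0 °C) should give the rearranged allylic chloride tert-butyl (2R,3R,4R,6R)-4-(tert-butyldimethylsilyloxy)-7-chloro-6-ethenyl-3-(hydroxymethyl)-2,6,8-trimethylnon-8-enoate F4 (both epimers at the chlorine-bearing carbon). Dess–Martin oxidation gives tert-butyl (2R,3S,4R,6R)-4-(tert-butyldimethylsilyloxy)-7-chloro-6-ethenyl-3-formyl-2,6,8-trimethylnon-8-enoate F5. CrCl2 in THF at high dilution (Nozaki–Hiyama allylation) converts the chloride into an allylchromium species that adds through its γ-carbon C5 to the C6 aldehyde in a chair transition state, which should give the same trans 2-isopropenyl alcohol 22.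

3. Step 20 (C15 hydroxylation). What may go wrong: attack at the wrong allylic site, further oxidation of the new allylic alcohol to the enal, or slow conversion with decomposition of the acrylate ester. The fallback sets out from 34 and comes back at 35. Ene-type chlorination of the isopropenyl group with Ca(OCl)2 and solid CO2 (CH2Cl2/H2O, 0 °C) should give (3R,3aS,4R,6R,7S,7aS)-7-(3-chloroprop-1-en-2-yl)-6-ethenyl-3,6-dimethyl-2-oxooctahydro-1-benzofuran-4-yl 2-[(4S)-2,2-dimethyl-1,3-dioxolan-4-yl]prop-2-enoate F6. Displacement with HCO2Na and Bu4NI (cat.) in DMF at 40 °C gives (3R,3aS,4R,6R,7S,7aS)-6-ethenyl-7-[3-(formyloxy)prop-1-en-2-yl]-3,6-dimethyl-2-oxooctahydro-1-benzofuran-4-yl 2-[(4S)-2,2-dimethyl-1,3-dioxolan-4-yl]prop-2-enoate F7. KHCO3 in MeOH at 0 °C removes the formyl group much faster than it touches the acrylate ester or the lactone, to give 35.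

Further compounds
F1 | step 3 | [(2S,3S)-3-[2-(tert-butyldimethylsilyloxy)ethyl]-3-methyloxiran-2-yl]methanol | OC[C@@H]1O[C@@]1(C)CCO[Si](C)(C)C(C)(C)C
F2 | step 3 | (2R,3S)-3-[2-(tert-butyldimethylsilyloxy)ethyl]-3,5-dimethylhex-4-ene-1,2-diol | OC[C@H](O)[C@@](C)(CCO[Si](C)(C)C(C)(C)C)C=C(C)C
F3 | step 3 | (2S)-2-[2-(tert-butyldimethylsilyloxy)ethyl]-2,4-dimethylpent-3-enal | O=C[C@@](C)(CCO[Si](C)(C)C(C)(C)C)C=C(C)C
F4 | step 13 | tert-butyl (2R,3R,4R,6R)-4-(tert-butyldimethylsilyloxy)-7-chloro-6-ethenyl-3-(hydroxymethyl)-2,6,8-trimethylnon-8-enoate (both C7 epimers) | OC[C@@H]([C@@H](C)C(=O)OC(C)(C)C)[C@H](O[Si](C)(C)C(C)(C)C)C[C@](C)(C=C)C(Cl)C(C)=C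
F5 | step 13 | tert-butyl (2R,3S,4R,6R)-4-(tert-butyldimethylsilyloxy)-7-chloro-6-ethenyl-3-formyl-2,6,8-trimethylnon-8-enoate (both C7 epimers) | O=C[C@@H]([C@@H](C)C(=O)OC(C)(C)C)[C@H](O[Si](C)(C)C(C)(C)C)C[C@](C)(C=C)C(Cl)C(C)=C
F6 | step 20 | (3R,3aS,4R,6R,7S,7aS)-7-(3-chloroprop-1-en-2-yl)-6-ethenyl-3,6-dimethyl-2-oxooctahydro-1-benzofuran-4-yl 2-[(4S)-2,2-dimethyl-1,3-dioxolan-4-yl]prop-2-enoate | C=C[C@@]1(C)C[C@@H](OC(=O)C(=C)[C@H]3COC(C)(C)O3)[C@H]2[C@@H](OC(=O)[C@@H]2C)[C@@H]1C(=C)CCl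
F7 | step 20 | (3R,3aS,4R,6R,7S,7aS)-6-ethenyl-7-[3-(formyloxy)prop-1-en-2-yl]-3,6-dimethyl-2-oxooctahydro-1-benzofuran-4-yl 2-[(4S)-2,2-dimethyl-1,3-dioxolan-4-yl]prop-2-enoate | C=C[C@@]1(C)C[C@@H](OC(=O)C(=C)[C@H]3COC(C)(C)O3)[C@H]2[C@@H](OC(=O)[C@@H]2C)[C@@H]1C(=C)COC=O
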